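**Plan**

1. Retrosynthesis: the eight aryl benzyl ethers and two silyl ethers come off last. The C3 carbinol goes back to a flavan-3-one and that to a C3 bromide. The C2–C3 and C3–C4 bonds of the upper ring C are then cut, so that C3 leaves as a one-carbon unit.
2. Enabling feature: in ring C, C3 is the only atom between C2 (bearing ring B) and C4 (bearing ring D through C8'). Without C3, the atoms O1, C2, C4, C4a and C8a form the furan of a flat 2,3-diarylbenzofuran made of rings A, B and D.
3. Further cuts: the benzofuran C2–ring B bond (C–H arylation), the furan ring itself (cyclodehydration of an aryloxymethyl ketone) and the ketone–C8' bond (aryllithium plus Weinreb amide).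
4. Forward order: rings D, E and F arrive intact from (−)-epicatechin, ring A comes in as a phenol, the furan closes, ring B is attached, and ring C arises last by expansion of the furan.
5. Stereochemistry: C2' and C3' come from (−)-epicatechin. C4' is set by DDQ hydroxylation anti to the 3'-silyloxy group. C2, C3 and C4 are set together by a ruthenium-catalysed transfer hydrogenation under dynamic kinetic resolution.
6. Naming: upper unit rings A (benzo), B (catechol), C (pyran) with unprimed positions; lower unit rings D (benzo), E (catechol), F (pyran) with primed positions.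

Key step: step 11

Assumption: with RuCl(p-cymene)[(R,R)-TsDPEN] the arene-fused C4 flank of the flavan-3-one is taken to play the part of the aryl group in the usual aryl ketone model, so that hydride reaches the C3 face leading to the (3S) carbinol.

**Route**

Step 1
Reactants: 1 (−)-epicatechin
Product: 2 tetra-O-benzyl-(−)-epicatechin (all four phenols as benzyl ethers; C3' hydroxyl free)
Conditions: BnBr, K2CO3, DMF, 0 °C → rt
Reagents that add atoms: benzyl bromide, BrCc1ccccc1
Why: Williamson ether synthesis under carbonate conditions should alkylate the four phenols and leave the less acidic secondary alcohol and both stereocentres untouched.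

Step 2
Reactants: 2 tetra-O-benzyl-(−)-epicatechin
Product: 3 C8'-bromo-tetra-O-benzyl-(−)-epicatechin
Conditions: NBS, CH2Cl2, −78 °C → rt
Reagents that add atoms: N-bromosuccinimide, O=C1CCC(=O)N1Br
Why: Electrophilic aromatic bromination of the phloroglucinol-type ring D with one equivalent of NBS should go to C8', the position between the pyran oxygen and the C7' ether, as is usual for benzylated flavan-3-ols.

Step 3
Reactants: 3 C8'-bromo-tetra-O-benzyl-(−)-epicatechin
Product: 4 C8'-bromo-tetra-O-benzyl-3'-O-(tert-butyldimethylsilyl)-(−)-epicatechin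
Conditions: TBSCl, imidazole, DMF, rt
Reagents that add atoms: tert-butyldimethylsilyl chloride, CC(C)(C)[Si](C)(C)Cl
Why: Silylation of the axial secondary alcohol removes the only acidic proton before halogen–lithium exchange and installs a group that later leaves with fluoride without touching benzylic C–O bonds.

Step 4
Reactants: 5 3,5-bis(benzyloxy)phenol; 6 2-chloro-N-methoxy-N-methylacetamide
Product: 7 2-[3,5-bis(benzyloxy)phenoxy]-N-methoxy-N-methylacetamide
Conditions: K2CO3, KI (cat.), acetone, reflux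
Reagents that add atoms: none
Why: Williamson O-alkylation of the phenoxide with the primary α-chloro amide, helped by in situ Finkelstein exchange, should give the aryloxyacetic Weinreb amide that carries ring A.

Step 5
Reactants: 4 C8'-bromo-tetra-O-benzyl-3'-O-TBS-(−)-epicatechin; 7 2-[3,5-bis(benzyloxy)phenoxy]-N-methoxy-N-methylacetamide
Product: 9 C8'-[(3,5-bis(benzyloxy)phenoxy)acetyl]-tetra-O-benzyl-3'-O-TBS-(−)-epicatechin, via C8' aryllithium 8 (not isolated)
Conditions: t-BuLi, THF, −78 °C; then 7, −78 → −20 °C; aq. NH4Cl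
Reagents that add atoms: none
Why: Bromine–lithium exchange at C8' followed by acylation stops at the ketone because the chelated tetrahedral adduct survives until work-up (Weinreb ketone synthesis), and the low temperature should favour addition over α-deprotonation of the amide.

Step 6
Reactants: 9 C8'-[(3,5-bis(benzyloxy)phenoxy)acetyl]-tetra-O-benzyl-3'-O-TBS-(−)-epicatechin
Product: 10 4,6-bis(benzyloxy)-3-(tetra-O-benzyl-3'-O-TBS-epicatechin-8'-yl)benzofuran (C2–H)
Conditions: Bi(OTf)3 (10 mol %), 4 Å MS, CH2Cl2, rt → 40 °C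
Reagents that add atoms: none
Why: Lewis-acid cyclodehydration of an α-aryloxy ketone (intramolecular Friedel–Crafts hydroxyalkylation at an ortho carbon of the very electron-rich dialkoxyphenoxy ring, then loss of water) should close the furan with the ketone carbon as C3, the two ortho positions being equivalent.

Step 7
Reactants: 10 4,6-bis(benzyloxy)-3-(tetra-O-benzyl-3'-O-TBS-epicatechin-8'-yl)benzofuran; 11 4-bromo-1,2-bis(benzyloxy)benzene
Product: 12 2-[3,4-bis(benzyloxy)phenyl]-4,6-bis(benzyloxy)-3-(tetra-O-benzyl-3'-O-TBS-epicatechin-8'-yl)benzofuran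
Conditions: Pd(OAc)2, PCy3·HBF4, K2CO3, PivOH (cat.), DMA, 110 °C
Reagents that add atoms: none
Why: Palladium-catalysed direct C–H arylation (concerted metalation–deprotonation with pivalate) should occur at C2 of the 3-arylbenzofuran, its most reactive C–H position, and so attach ring B.

Step 8
Reactants: 12 2-[3,4-bis(benzyloxy)phenyl]-4,6-bis(benzyloxy)-3-(tetra-O-benzyl-3'-O-TBS-epicatechin-8'-yl)benzofuran
Product: 13 C4'-hydroxy derivative of 12 (3',4'-trans; lower unit 2'R,3'R,4'S)
Conditions: DDQ, CH2Cl2/H2O, 0 °C → rt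
Reagents that add atoms: water, O
Why: DDQ benzylic oxidation abstracts hydride from the C4' methylene activated by the ortho and para oxygens of ring D, and water should trap the cation from the face opposite the axial 3'-silyloxy group to set the 3',4'-trans carbinol, while the benzofuran half offers no abstractable hydrogen.

Step 9
Reactants: 13 C4'-hydroxy derivative of 12
Product: 14 2-[3,4-bis(benzyloxy)phenyl]-4,6-bis(benzyloxy)-3-(tetra-O-benzyl-3',4'-bis-O-TBS-epicatechin-4'-ol-8'-yl)benzofuran (rotamer mixture about the C3–C8' axis)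
Conditions: TBSCl, imidazole, DMAP (cat.), DMF, 40 °C
Reagents that add atoms: tert-butyldimethylsilyl chloride, CC(C)(C)[Si](C)(C)Cl
Why: Silylation under non-acidic conditions masks the benzylic carbinol against O–H insertion of the carbene and against ionisation, without any Lewis acid that could ionise C4'.

Step 10
Reactants: 15 phenylmercury chloride; 16 bromoform
Product: 17 phenyl(tribromomethyl)mercury
Conditions: KOt-Bu, benzene, 5 °C
Reagents that add atoms: none
Why: Deprotonation of bromoform and capture of the tribromomethyl anion by the arylmercury chloride is the standard preparation of this neutral dibromocarbene transfer reagent.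

Step 11
Reactants: 14 bis-O-TBS 2,3-diarylbenzofuran; 17 phenyl(tribromomethyl)mercury
Product: 19 3-bromo-5,7-bis(benzyloxy)-2-[3,4-bis(benzyloxy)phenyl]-4-(tetra-O-benzyl-3',4'-bis-O-TBS-epicatechin-4'-ol-8'-yl)chromenylium bromide, via dibromocyclopropane 18 (not isolated)
Conditions: benzene, 80 °C, argon, 2,6-di-tert-butyl-4-methylpyridine (0.2 equiv); PhHgBr filtered off, salt triturated with dry Et2O and used at once
Reagents that add atoms: none
Why: Proposed new method: thermal release of dibromocarbene from 17 in a neutral medium should be followed by [2+1] addition of the electrophilic carbene to the enol-ether-like C2=C3 bond of the benzofuran, and the fused dibromocyclopropane 18 is expected to open at once by disrotatory electrocyclic cleavage of the old C2–C3 bond with loss of the bromine syn to the five-membered ring, assisted by the O1 lone pair, so that the carbene carbon becomes C3 bonded to C2 and C4. The closest known reaction type is the dihalocarbene ring expansion of benzofurans, indenes and indoles to 3-halo six-membered rings (Ciamician–Dennstedt type), which has not been shown on a tetrasubstituted 2,3-diarylbenzofuran. Ring C is closed as an aromatic six-membered benzopyrylium ring by expansion of the furan (cyclopropanation, then two-electron electrocyclic opening), not by cyclisation of a chain. No stereocentre is created, because the upper half stays flat and the lower-unit centres are not involved. The step needs chemoselective addition at the hindered furan bond instead of insertion into benzylic C–H bonds or attack on the alkoxyarene rings, and the only bias is the high electron density of the 4,6-dialkoxybenzofuran C2=C3 bond, supported by a small excess of reagent. The neutral conditions give the cation with the second carbene bromine as its counter-ion and spare the acid-labile C4' silyl ether.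

Step 12
Reactants: 19 3-bromo-4-arylflavylium bromide
Product: 20 3-bromo-5,7-bis(benzyloxy)-2-[3,4-bis(benzyloxy)phenyl]-4-(tetra-O-benzyl-3',4'-bis-O-TBS-epicatechin-4'-ol-8'-yl)-2H-chromene (mixture at C2 and about the C4–C8' axis)
Conditions: NaBH4, THF/i-PrOH, −40 → 0 °C (salt added to the hydride)
Reagents that add atoms: none
Why: Hydride addition to a benzopyrylium cation should occur at C2 because C4 is shielded by the ortho-disubstituted ring D and the peri C5 ether; the new C2 centre is erased in step 13, and a 4H-chromene isomer would lead to the same ketone.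

Step 13
Reactants: 20 3-bromo-2H-chromene
Product: 23 5,7-bis(benzyloxy)-2-[3,4-bis(benzyloxy)phenyl]-4-(tetra-O-benzyl-3',4'-bis-O-TBS-epicatechin-4'-ol-8'-yl)chroman-3-one (interconverting C2/C4 epimers), via C3 vinyllithium 21 (not isolated), via lithium C3 triisopropoxyborate 22 (not isolated)
Conditions: B(Oi-Pr)3, n-BuLi, THF/toluene, −78 °C; then 30% H2O2, aq. NaHCO3, 0 °C
Reagents that add atoms: hydrogen peroxide, OO
Why: Bromine–lithium exchange with the borate ester already present (in situ quench) should intercept the vinyllithium before β-elimination of the ring aryloxide, and peroxide oxidation of the alkenylborate (1,2-metallate shift) gives the enol, which tautomerises to the flavan-3-one.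

Step 14
Reactants: 23 2,4-diarylchroman-3-one
Product: 24 all-cis carbinol: upper unit (2S,3S,4R) with free C3–OH, four upper and four lower aryl benzyl ethers, lower unit 3',4'-bis-O-TBS
Conditions: RuCl(p-cymene)[(R,R)-TsDPEN] (5 mol %), HCO2H/Et3N (1:1), DMF, 40 °C, degassed
Reagents that add atoms: none
Why: In this Noyori–Ikariya transfer hydrogenation under dynamic kinetic resolution both α-carbons (C2 and C4) epimerise through their enols in the amine-rich medium, and the catalyst should reduce the 2,4-cis-diaryl ketone from the face opposite both aryl groups, so that C2, C3 and C4 are set together as the all-cis array, with the absolute sense coming from the catalyst.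

Step 15
Reactants: 24 all-cis bis-silyl carbinol
Product: 25 octa-O-benzyl triol (C3, C3' and C4' hydroxyls free; all eight phenols as benzyl ethers)
Conditions: TBAF, THF, 0 °C → rt
Reagents that add atoms: none
Why: Fluoride-mediated desilylation cleaves both secondary silyl ethers under non-reducing conditions that leave the benzyl aryl ethers and the benzylic carbinol untouched.

Step 16
Reactants: 25 octa-O-benzyl triol
Product: 26 target, upper unit (2S,3S,4R), lower unit (2'R,3'R,4'S), C4–C8' linked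
Conditions: H2 (1 atm), Pd(OH)2/C, THF/MeOH, rt, stopped at full conversion
Reagents that add atoms: none
Why: Hydrogenolysis of the eight benzyl aryl ethers is fast in neutral solvent, so a short reaction should spare the slower benzylic C4'–OH bond and the C4–C8' bond.

**Compound list**

1 | (−)-epicatechin | O[C@@H]1Cc2c(O)cc(O)cc2O[C@@H]1c1ccc(O)c(O)c1 | starting material
2 | tetra-O-benzyl-(−)-epicatechin | O[C@@H]1Cc2c(OCc9ccccc9)cc(OCc9ccccc9)cc2O[C@@H]1c1ccc(OCc9ccccc9)c(OCc9ccccc9)c1 | intermediate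
3 | C8'-bromo-tetra-O-benzyl-(−)-epicatechin | O[C@@H]1Cc2c(OCc9ccccc9)cc(OCc9ccccc9)c(Br)c2O[C@@H]1c1ccc(OCc9ccccc9)c(OCc9ccccc9)c1 | intermediate
4 | C8'-bromo-tetra-O-benzyl-3'-O-TBS-(−)-epicatechin | CC(C)(C)[Si](C)(C)O[C@@H]1Cc2c(OCc9ccccc9)cc(OCc9ccccc9)c(Br)c2O[C@@H]1c1ccc(OCc9ccccc9)c(OCc9ccccc9)c1 | intermediate
5 | 3,5-bis(benzyloxy)phenol | Oc1cc(OCc9ccccc9)cc(OCc9ccccc9)c1 | starting material
6 | 2-chloro-N-methoxy-N-methylacetamide | CON(C)C(=O)CCl | starting material
7 | 2-[3,5-bis(benzyloxy)phenoxy]-N-methoxy-N-methylacetamide | CON(C)C(=O)COc1cc(OCc9ccccc9)cc(OCc9ccccc9)c1 | intermediate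
8 | C8' aryllithium from 4 | CC(C)(C)[Si](C)(C)O[C@@H]1Cc2c(OCc9ccccc9)cc(OCc9ccccc9)c([Li])c2O[C@@H]1c1ccc(OCc9ccccc9)c(OCc9ccccc9)c1 | intermediate
9 | C8'-[(3,5-bis(benzyloxy)phenoxy)acetyl]-tetra-O-benzyl-3'-O-TBS-(−)-epicatechin | CC(C)(C)[Si](C)(C)O[C@@H]1Cc2c(OCc9ccccc9)cc(OCc9ccccc9)c(C(=O)COc3cc(OCc9ccccc9)cc(OCc9ccccc9)c3)c2O[C@@H]1c1ccc(OCc9ccccc9)c(OCc9ccccc9)c1 | intermediate
10 | 4,6-bis(benzyloxy)-3-(tetra-O-benzyl-3'-O-TBS-epicatechin-8'-yl)benzofuran | c9ccccc9COc1cc(OCc9ccccc9)c2c(c1)occ2-c1c(OCc9ccccc9)cc(OCc9ccccc9)c2c1O[C@H](c1ccc(OCc9ccccc9)c(OCc9ccccc9)c1)[C@H](O[Si](C)(C)C(C)(C)C)C2 | intermediate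
11 | 4-bromo-1,2-bis(benzyloxy)benzene | Brc1ccc(OCc9ccccc9)c(OCc9ccccc9)c1 | starting material
12 | 2-[3,4-bis(benzyloxy)phenyl]-4,6-bis(benzyloxy)-3-(tetra-O-benzyl-3'-O-TBS-epicatechin-8'-yl)benzofuran | c9ccccc9COc1cc(OCc9ccccc9)c2c(c1)oc(-c1ccc(OCc9ccccc9)c(OCc9ccccc9)c1)c2-c1c(OCc9ccccc9)cc(OCc9ccccc9)c2c1O[C@H](c1ccc(OCc9ccccc9)c(OCc9ccccc9)c1)[C@H](O[Si](C)(C)C(C)(C)C)C2 | intermediate
13 | C4'-hydroxy derivative of 12 (3',4'-trans) | c9ccccc9COc1cc(OCc9ccccc9)c2c(c1)oc(-c1ccc(OCc9ccccc9)c(OCc9ccccc9)c1)c2-c1c(OCc9ccccc9)cc(OCc9ccccc9)c2c1O[C@H](c1ccc(OCc9ccccc9)c(OCc9ccccc9)c1)[C@H](O[Si](C)(C)C(C)(C)C)[C@H]2O | intermediate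
14 | 3',4'-bis-O-TBS 2,3-diarylbenzofuran (key-step precursor) | c9ccccc9COc1cc(OCc9ccccc9)c2c(c1)oc(-c1ccc(OCc9ccccc9)c(OCc9ccccc9)c1)c2-c1c(OCc9ccccc9)cc(OCc9ccccc9)c2c1O[C@H](c1ccc(OCc9ccccc9)c(OCc9ccccc9)c1)[C@H](O[Si](C)(C)C(C)(C)C)[C@H]2O[Si](C)(C)C(C)(C)C | intermediate
15 | phenylmercury chloride | Cl[Hg]c1ccccc1 | starting material
16 | bromoform | BrC(Br)Br | starting material
17 | phenyl(tribromomethyl)mercury | BrC(Br)(Br)[Hg]c1ccccc1 | intermediate
18 | 1,1-dibromocyclopropa[b]benzofuran adduct of 14 (carbene carbon bridging old C2 and C3) | c9ccccc9COc1cc(OCc9ccccc9)c2c(c1)OC1(c3ccc(OCc9ccccc9)c(OCc9ccccc9)c3)C(Br)(Br)C21c1c(OCc9ccccc9)cc(OCc9ccccc9)c2c1O[C@H](c1ccc(OCc9ccccc9)c(OCc9ccccc9)c1)[C@H](O[Si](C)(C)C(C)(C)C)[C@H]2O[Si](C)(C)C(C)(C)C | intermediate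
19 | 3-bromo-4-arylflavylium bromide (key-step product) | c9ccccc9COc1cc(OCc9ccccc9)c2c(c1)[o+]c(-c1ccc(OCc9ccccc9)c(OCc9ccccc9)c1)c(Br)c2-c1c(OCc9ccccc9)cc(OCc9ccccc9)c2c1O[C@H](c1ccc(OCc9ccccc9)c(OCc9ccccc9)c1)[C@H](O[Si](C)(C)C(C)(C)C)[C@H]2O[Si](C)(C)C(C)(C)C.[Br-] | intermediate
20 | 3-bromo-4-aryl-2H-chromene | c9ccccc9COc1cc(OCc9ccccc9)c2c(c1)OC(c1ccc(OCc9ccccc9)c(OCc9ccccc9)c1)C(Br)=C2c1c(OCc9ccccc9)cc(OCc9ccccc9)c2c1O[C@H](c1ccc(OCc9ccccc9)c(OCc9ccccc9)c1)[C@H](O[Si](C)(C)C(C)(C)C)[C@H]2O[Si](C)(C)C(C)(C)C | intermediate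
21 | C3 vinyllithium | c9ccccc9COc1cc(OCc9ccccc9)c2c(c1)OC(c1ccc(OCc9ccccc9)c(OCc9ccccc9)c1)C([Li])=C2c1c(OCc9ccccc9)cc(OCc9ccccc9)c2c1O[C@H](c1ccc(OCc9ccccc9)c(OCc9ccccc9)c1)[C@H](O[Si](C)(C)C(C)(C)C)[C@H]2O[Si](C)(C)C(C)(C)C | intermediate
22 | lithium C3 triisopropoxyborate | c9ccccc9COc1cc(OCc9ccccc9)c2c(c1)OC(c1ccc(OCc9ccccc9)c(OCc9ccccc9)c1)C([B-](OC(C)C)(OC(C)C)OC(C)C)=C2c1c(OCc9ccccc9)cc(OCc9ccccc9)c2c1O[C@H](c1ccc(OCc9ccccc9)c(OCc9ccccc9)c1)[C@H](O[Si](C)(C)C(C)(C)C)[C@H]2O[Si](C)(C)C(C)(C)C.[Li+] | intermediate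
23 | 2,4-diarylchroman-3-one (C2/C4 epimers) | c9ccccc9COc1cc(OCc9ccccc9)c2c(c1)OC(c1ccc(OCc9ccccc9)c(OCc9ccccc9)c1)C(=O)C2c1c(OCc9ccccc9)cc(OCc9ccccc9)c2c1O[C@H](c1ccc(OCc9ccccc9)c(OCc9ccccc9)c1)[C@H](O[Si](C)(C)C(C)(C)C)[C@H]2O[Si](C)(C)C(C)(C)C | intermediate
24 | all-cis (2S,3S,4R) carbinol, lower unit bis-O-TBS | c9ccccc9COc1cc(OCc9ccccc9)c2c(c1)O[C@@H](c1ccc(OCc9ccccc9)c(OCc9ccccc9)c1)[C@@H](O)[C@H]2c1c(OCc9ccccc9)cc(OCc9ccccc9)c2c1O[C@H](c1ccc(OCc9ccccc9)c(OCc9ccccc9)c1)[C@H](O[Si](C)(C)C(C)(C)C)[C@H]2O[Si](C)(C)C(C)(C)C | intermediate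
25 | octa-O-benzyl triol | c9ccccc9COc1cc(OCc9ccccc9)c2c(c1)O[C@@H](c1ccc(OCc9ccccc9)c(OCc9ccccc9)c1)[C@@H](O)[C@H]2c1c(OCc9ccccc9)cc(OCc9ccccc9)c2c1O[C@H](c1ccc(OCc9ccccc9)c(OCc9ccccc9)c1)[C@H](O)[C@H]2O | intermediate
26 | CNP0114173.1 | Oc1cc(O)c2c(c1)O[C@@H](c1ccc(O)c(O)c1)[C@@H](O)[C@H]2c1c(O)cc(O)c2c1O[C@H](c1ccc(O)c(O)c1)[C@H](O)[C@H]2O | target

**Step count and risks**

Total: 16 steps. Longest linear sequence: 14 steps (1–3, 5–9, 11–16).

Step 11 (proposed new method). The carbene may be consumed by insertion into the many benzylic and α-oxy C–H bonds or by attack on the alkoxyarene rings faster than it adds to the crowded furan bond. The cation, once formed, may also ionise the C4' silyl ether if traces of HBr arise. The fallback uses known chemistry, sets out from 2 and 4 and returns at 23. Oxidation of 2 with Dess–Martin periodinane gives tetra-O-benzylflavan-3-one F1. Compound 4 is hydroxylated at C4' with DDQ/H2O to the carbinol F2 and silylated (TBSCl, imidazole) to the bis-silyl aryl bromide F3. Palladium-catalysed α-arylation of the ketone F1 with F3 (Pd2(dba)3, P(t-Bu)3, NaOt-Bu, toluene, 80 °C) at the more acidic, less hindered benzylic C4 methylene then forms the C4–C8' bond and gives 23, from which steps 14–16 follow.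

Step 14. The facial preference of the catalyst may be weak or opposite to the model, the chiral lower unit may override it, or epimerisation at the hindered C4 may be too slow for a fully dynamic resolution. The fallback sets out from 23 and returns at 24. Substrate-controlled reduction with LiBH(s-Bu)3 in THF at −78 °C (equatorial attack, as in the catechin-to-epicatechin inversion) should give the two all-cis carbinols. These are 24 and its upper-unit antipode F4, which are diastereomers because of the fixed lower unit and would be separated by chromatography. F4 is recycled to 23 with Dess–Martin periodinane.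

Step 13. The 3-lithio-2H-chromene may open by anti-periplanar β-elimination of the ring aryloxide before it is borylated, exchange at the tetrasubstituted bromide may be slow, and the electron-rich ketone may be over-oxidised by peroxide. The fallback sets out from 20 and returns at 23. Miyaura borylation (B2pin2, PdCl2(dppf), KOAc, dioxane, 80 °C) avoids any organolithium and gives the C3 pinacol boronate F5. Oxidation of F5 with NaBO3·4H2O in THF/H2O gives 23.

**Further compounds**

F1 | step 11 | tetra-O-benzylflavan-3-one | O=C1Cc2c(OCc9ccccc9)cc(OCc9ccccc9)cc2O[C@@H]1c1ccc(OCc9ccccc9)c(OCc9ccccc9)c1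
F2 | step 11 | C8'-bromo-tetra-O-benzyl-3'-O-TBS-epicatechin-4'-ol (3',4'-trans) | Brc1c(OCc9ccccc9)cc(OCc9ccccc9)c2c1O[C@H](c1ccc(OCc9ccccc9)c(OCc9ccccc9)c1)[C@H](O[Si](C)(C)C(C)(C)C)[C@H]2O
F3 | step 11 | C8'-bromo-tetra-O-benzyl-3',4'-bis-O-TBS-epicatechin-4'-ol | Brc1c(OCc9ccccc9)cc(OCc9ccccc9)c2c1O[C@H](c1ccc(OCc9ccccc9)c(OCc9ccccc9)c1)[C@H](O[Si](C)(C)C(C)(C)C)[C@H]2O[Si](C)(C)C(C)(C)C
F4 | step 14 | all-cis (2R,3R,4S) upper-unit diastereomer of 24 | c9ccccc9COc1cc(OCc9ccccc9)c2c(c1)O[C@H](c1ccc(OCc9ccccc9)c(OCc9ccccc9)c1)[C@H](O)[C@@H]2c1c(OCc9ccccc9)cc(OCc9ccccc9)c2c1O[C@H](c1ccc(OCc9ccccc9)c(OCc9ccccc9)c1)[C@H](O[Si](C)(C)C(C)(C)C)[C@H]2O[Si](C)(C)C(C)(C)C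
F5 | step 13 | C3 pinacol boronate of the 2H-chromene | c9ccccc9COc1cc(OCc9ccccc9)c2c(c1)OC(c1ccc(OCc9ccccc9)c(OCc9ccccc9)c1)C(B3OC(C)(C)C(C)(C)O3)=C2c1c(OCc9ccccc9)cc(OCc9ccccc9)c2c1O[C@H](c1ccc(OCc9ccccc9)c(OCc9ccccc9)c1)[C@H](O[Si](C)(C)C(C)(C)C)[C@H]2O[Si](C)(C)C(C)(C)C
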